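Ring D, the five-membered lactol lactone, is taken apart last: its CH carbon, the aryl–C bond to C6 and the C–O bond to the C7 carboxyl oxygen all come from dibromomethane in one carboxylate-directed palladium C–H alkylation–lactonisation. The step exploits that ring B of the depsidone (dibenzo[b,e][1,4]dioxepin-11-one locants) keeps a single hydrogen, C6–H, ortho to the C7 carboxyl carbon and beside ether oxygen O5, so the lactone carbonyl must end next to the C8 oxygen. The precursor is tricyclic acid 18 with rings A, B and C complete, both phenols as methyl ethers and the C9 hydroxymethyl silylated. Fumaroylation, benzylic oxidation, demethylation and an enzymatic dynamic resolution then deliver the (R)-lactol.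

Key step: step 14

Assumption: the ring D lactol carbon (a hemiacylal) can epimerise through the ring-opened aldehyde–acid; it is taken to hold its configuration in cold, neutral, water-free medium, so (R) is set in the last two steps with a lipase whose enantiopreference is fixed by screening.

Locants: ring A = C1–C4 (C1 methyl, C3 oxygen, C4 formyl); ring B = C6–C9 (C6 hydrogen or ring D carbon, C7 carboxyl, C8 oxygen, C9 CH2O); ring C = the seven-membered lactone (O5, O10, C11); ring D = the five-membered lactone on C6–C7.

**Ring B fragment**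

Step 1
Reactants: 1 methyl 4-hydroxy-2-methoxybenzoate
Product: 2 methyl 5-bromo-4-hydroxy-2-methoxybenzoate
Conditions: NBS (1.0 equiv), MeCN, 0 °C to rt
Reagents that add atoms: N-bromosuccinimide, O=C1CCC(=O)N1Br
Why: Electrophilic aromatic bromination: the hydroxyl directs ortho and the methoxy group para to the same carbon (C5), the other ortho carbon (C3) lies between two substituents, and the bromine both blocks C5 for step 2 and later becomes the ether oxygen.

Step 2
Reactants: 2 methyl 5-bromo-4-hydroxy-2-methoxybenzoate
Product: 3 methyl 5-bromo-3-formyl-4-hydroxy-2-methoxybenzoate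
Conditions: MgCl2, Et3N, paraformaldehyde, MeCN, reflux; aq. HCl work-up
Reagents that add atoms: formaldehyde (as paraformaldehyde), C=O
Why: Casnati–Skattebøl ortho-formylation: the magnesium phenoxide delivers formaldehyde to the only free position ortho to the hydroxyl (C3) and a second formaldehyde oxidises the benzylic alkoxide, so no regiochemical choice remains.

Step 3
Reactants: 3 methyl 5-bromo-3-formyl-4-hydroxy-2-methoxybenzoate
Product: 4 methyl 5-bromo-4-hydroxy-3-(hydroxymethyl)-2-methoxybenzoate
Conditions: NaBH4, MeOH–THF, 0 °C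
Reagents that add atoms: none
Why: Hydride reduction: NaBH4 reduces the aryl aldehyde at 0 °C and leaves the methyl ester and the aryl bromide untouched.

Step 4
Reactants: 4 methyl 5-bromo-4-hydroxy-3-(hydroxymethyl)-2-methoxybenzoate
Product: 5 methyl 8-bromo-5-methoxy-2,2-dimethyl-4H-1,3-benzodioxine-6-carboxylate
Conditions: 2,2-dimethoxypropane, TsOH·H2O (cat.), acetone, rt
Reagents that add atoms: 2,2-dimethoxypropane, COC(C)(C)OC
Why: Acid-catalysed transketalisation: the ortho-hydroxybenzyl alcohol closes to the six-membered isopropylidene acetal, which masks the phenol oxygen and the hydroxymethyl group together, so that only the oxygen introduced in step 5 can act as nucleophile later.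

Step 5
Reactants: 5 methyl 8-bromo-5-methoxy-2,2-dimethyl-4H-1,3-benzodioxine-6-carboxylate
Product: 7 methyl 8-hydroxy-5-methoxy-2,2-dimethyl-4H-1,3-benzodioxine-6-carboxylate, via pinacol boronate 6 (not isolated)
Conditions: B2pin2, Pd(dppf)Cl2 (3 mol%), KOAc, 1,4-dioxane, 90 °C; then 30% H2O2, aq. NaOH, THF, 0 °C
Reagents that add atoms: hydrogen peroxide, OO (phenol oxygen); bis(pinacolato)diboron, CC1(C)OB(OC1(C)C)B1OC(C)(C)C(C)(C)O1 (boron of 6 only)
Why: Miyaura borylation followed by oxidation of the C–B bond (aryl shift to the peroxide oxygen) replaces bromine by hydroxyl at the same carbon; zerovalent palladium formed from Pd(dppf)Cl2 inserts only into the C–Br bond, and ketal and ester tolerate the brief cold alkaline peroxide.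

**Ring A fragment**

Step 6
Reactants: 8 1-fluoro-3-methoxy-5-methylbenzene
Product: 9 2-bromo-1-fluoro-5-methoxy-3-methylbenzene
Conditions: NBS, MeCN, 0 °C to rt
Reagents that add atoms: N-bromosuccinimide, O=C1CCC(=O)N1Br
Why: Electrophilic aromatic bromination of an anisole with NBS in acetonitrile is strongly para-selective, and the para carbon is also ortho to fluorine and methyl, so bromine should enter between F and CH3.

Step 7
Reactants: 9 2-bromo-1-fluoro-5-methoxy-3-methylbenzene
Product: 11 3-bromo-2-fluoro-6-methoxy-4-methylbenzaldehyde, via aryllithium 10 (not isolated)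
Conditions: LiN(i-Pr)2, THF, −78 °C; then DMF, −78 to 0 °C; aq. NH4Cl
Reagents that add atoms: N,N-dimethylformamide, CN(C)C=O
Why: Directed ortho-metalation: the hydrogen flanked by fluorine and methoxy is the most acidic, the amide base does not exchange the bromine, and aryllithium 10 (stable at −78 °C) is formylated by DMF.

Step 8
Reactants: 11 3-bromo-2-fluoro-6-methoxy-4-methylbenzaldehyde
Product: 12 2-fluoro-3-formyl-4-methoxy-6-methylbenzoic acid
Conditions: Pd(OAc)2 (3 mol%), Xantphos, CO (1 atm), Et3N, 1,4-dioxane–H2O, 80 °C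
Reagents that add atoms: carbon monoxide, [C-]#[O+]; water, O
Why: Palladium-catalysed hydroxycarbonylation: zerovalent palladium inserts into the C–Br bond, CO inserts and water cleaves the acylpalladium to the acid, while the amine–water medium is too weakly nucleophilic to attack the activated C–F bond or the aldehyde.

**Union and ring C**

Step 9
Reactants: 7 methyl 8-hydroxy-5-methoxy-2,2-dimethyl-4H-1,3-benzodioxine-6-carboxylate; 12 2-fluoro-3-formyl-4-methoxy-6-methylbenzoic acid
Product: 13 3-formyl-4-methoxy-2-{[5-methoxy-6-(methoxycarbonyl)-2,2-dimethyl-4H-1,3-benzodioxin-8-yl]oxy}-6-methylbenzoic acid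
Conditions: K2CO3 (3 equiv), DMSO, 90 °C; aq. citric acid work-up
Reagents that add atoms: none
Why: Nucleophilic aromatic substitution (addition–elimination): the fluorine of 12 is activated by the ortho formyl group, which takes up the charge of the Meisenheimer adduct, and the only free hydroxyl of 7 is the one on C8, so the diaryl ether forms with unambiguous regiochemistry.

Step 10
Reactants: 13 diaryl ether acetonide (as above)
Product: 14 3-formyl-2-[2-hydroxy-3-(hydroxymethyl)-4-methoxy-5-(methoxycarbonyl)phenoxy]-4-methoxy-6-methylbenzoic acid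
Conditions: AcOH–H2O (4:1), 45 °C
Reagents that add atoms: none
Why: Acid-catalysed ketal hydrolysis frees the phenol needed for ring C and the hydroxymethyl group, while esters, aldehyde and diaryl ether are stable to warm aqueous acetic acid.

Step 11
Reactants: 14 diol acid (as above)
Product: 16 2-[3-({[tert-butyl(diphenyl)silyl]oxy}methyl)-2-hydroxy-4-methoxy-5-(methoxycarbonyl)phenoxy]-3-formyl-4-methoxy-6-methylbenzoic acid, via bis-silyl derivative 15 (not isolated)
Conditions: TBDPSCl (2.3 equiv), imidazole, DMF, 0 °C to rt; then K2CO3, MeOH–H2O, 0 °C; aq. citric acid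
Reagents that add atoms: tert-butyl(chloro)diphenylsilane, CC(C)(C)[Si](Cl)(c1ccccc1)c1ccccc1
Why: Silyl ether formation: the primary alcohol and the carboxylic acid are silylated while the doubly ortho-substituted phenol is not, and the labile silyl ester of 15 is cleaved by cold carbonate in methanol so that only the robust primary silyl ether remains (a silyl ether survives the later radical-free steps and, unlike a benzyl ether, is removed without hydrogenolysis or Lewis acid).

Step 12
Reactants: 16 silyl ether hydroxy acid (as above)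
Product: 17 methyl 9-({[tert-butyl(diphenyl)silyl]oxy}methyl)-4-formyl-3,8-dimethoxy-1-methyl-11-oxo-11H-dibenzo[b,e][1,4]dioxepine-7-carboxylate
Conditions: DCC, DMAP (cat.), CH2Cl2 (0.005 M), 0 °C to rt
Reagents that add atoms: none
Why: Carbodiimide-mediated lactonisation (Steglich type): only one carboxylic acid and one hydroxyl are free and they are held ortho across the diaryl ether, so the seven-membered aryl ester of ring C closes under high dilution.

Step 13
Reactants: 17 depsidone methyl ester (as above)
Product: 18 9-({[tert-butyl(diphenyl)silyl]oxy}methyl)-4-formyl-3,8-dimethoxy-1-methyl-11-oxo-11H-dibenzo[b,e][1,4]dioxepine-7-carboxylic acid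
Conditions: LiI (5 equiv), EtOAc, reflux, dark; then cold 0.5 M HCl
Reagents that add atoms: none
Why: Nucleophilic ester dealkylation: iodide attacks the methyl carbon of the methyl ester in an SN2 process that the aryl ester of ring C, the aryl methyl ethers (at this temperature) and the silyl ether cannot undergo, so the acid is freed without hydroxide that would open the depsidone.

**Key step**

Step 14
Reactants: 18 depsidone 7-carboxylic acid (as above); 19 dibromomethane
Product: 21 ring D phthalide: 9-({[tert-butyl(diphenyl)silyl]oxy}methyl)-4-formyl-3,8-dimethoxy-1-methyl depsidone with the lactone C7–C(=O)–O–CH2–C6, via bromomethyl acid 20 (not isolated)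
Conditions: Pd(OAc)2 (10 mol%), K2HPO4 (3 equiv), CH2Br2 (solvent), 140 °C, sealed tube
Reagents that add atoms: dibromomethane (19), BrCBr
Why: The potassium carboxylate of 18 binds Pd(OAc)2 (divalent palladium) and delivers it to C6–H, which is cleaved by concerted metalation–deprotonation to a five-membered palladacycle; oxidative addition of dibromomethane (to a tetravalent palladium alkyl) and C–C reductive elimination should give the 6-bromomethyl acid 20 and return divalent palladium. The closest known reaction type is the Pd(OAc)2-catalysed ortho C–H alkylation of benzoic acids with dihaloalkanes that ends in lactonisation to phthalides. Ring D then closes by intramolecular SN2 displacement of bromide by the C7 carboxylate, a 5-exo-tet closure. No stereocentre is formed. Only site selectivity is needed: C6–H is the single position ortho to the carboxylate (C8 carries OMe), the C2–H of ring A has no neighbouring carboxylate and the ring C ester cannot bind the metal as an anion, so one palladacycle is possible and the lactone carbonyl necessarily sits on C7 next to the C8 methoxy group. Aldehyde, aryl ester, methyl ethers and silyl ether should be inert to the phosphate-buffered, oxidant-free medium.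

**From the phthalide to the target**

Step 15
Reactants: 21 ring D phthalide silyl ether (as above)
Product: 22 9-(hydroxymethyl)-4-formyl-3,8-dimethoxy-1-methyl depsidone with ring D phthalide
Conditions: HF·pyridine, THF–pyridine, 0 °C to rt
Reagents that add atoms: none
Why: Fluoride-mediated desilylation: buffered HF·pyridine cleaves the Si–O bond under mildly acidic conditions that leave both lactones and the aldehyde intact.

Step 16
Reactants: 22 phthalide alcohol (as above); 23 (E)-4-tert-butoxy-4-oxobut-2-enoic acid (mono-tert-butyl fumarate)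
Product: 24 tert-butyl (E)-but-2-enedioate ester of the C9 hydroxymethyl group of 22
Conditions: EDC·HCl, DMAP (cat.), CH2Cl2, 0 °C to rt
Reagents that add atoms: (E)-4-tert-butoxy-4-oxobut-2-enoic acid (23), OC(=O)/C=C/C(=O)OC(C)(C)C
Why: Steglich esterification: the carbodiimide-activated half ester acylates the only hydroxyl group of 22 (phenols masked, lactol not yet present), and the tert-butyl group keeps the second carboxyl from reacting.

Step 17
Reactants: 24 fumarate diester (as above)
Product: 25 geminal diacetate of 24 (C4 carries CH(OAc)2 in place of CHO)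
Conditions: Ac2O, I2 (10 mol%), CH2Cl2, rt
Reagents that add atoms: acetic anhydride, CC(=O)OC(C)=O
Why: Acylal formation: iodine-catalysed addition of acetic anhydride across the formyl C=O removes the easily abstracted aldehydic hydrogen before the radical step, and the diacetate is hydrolysed again in that step.

Step 18
Reactants: 25 geminal diacetate (as above)
Product: 27 racemic ring D lactol (C6–CH(OH)–O–C(=O)–C7) with free C4 formyl, both methyl ethers and the tert-butyl fumarate, via lactol bromide 26 (not isolated)
Conditions: NBS (1.05 equiv), AIBN (cat.), PhCF3, 80 °C; then THF–H2O, 45 °C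
Reagents that add atoms: water, O (lactol oxygen); N-bromosuccinimide, O=C1CCC(=O)N1Br (bromine of 26 only)
Why: Wohl–Ziegler bromination then SN1 hydrolysis: the ring D methylene is the only benzylic C–H fixed in a planar ring next to oxygen, whereas the C9 methylene and the diacetate carbon are acyloxy-deactivated and twisted out of conjugation by two ortho substituents and the ring A methyl sits on the most electron-poor ring, so bromine should enter at ring D; water then replaces bromide through the oxygen-stabilised cation, the liberated HBr hydrolyses the diacetate, and the new lactol centre forms as a racemate that is resolved in steps 20 and 21.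

Step 19
Reactants: 27 racemic lactol (as above)
Product: 28 racemic target: (E)-4-oxobut-2-enoic acid ester of the C9 hydroxymethyl group of the 4-formyl-3,8-dihydroxy-1-methyl depsidone bearing the ring D lactol
Conditions: BCl3 (6 equiv), CH2Cl2, −78 to 0 °C; then H2O–THF, 0 °C
Reagents that add atoms: none
Why: Chelation-assisted ether cleavage: BCl3 binds the carbonyl oxygen next to each methoxy group (ring A formyl, ring D lactone carbonyl), chloride removes the methyl groups, the tert-butyl ester is lost as tert-butyl chloride, and at or below 0 °C the benzylic fumarate, ring C and the lactol (restored on aqueous work-up) should survive.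

Step 20
Reactants: 28 racemic target (as above)
Product: 29 (R)-lactol acetate of the target (ring D C6–CH(OAc)–O)
Conditions: immobilised Burkholderia cepacia lipase, vinyl acetate, THF–t-BuOMe, 35 °C
Reagents that add atoms: vinyl acetate, C=COC(C)=O
Why: Lipase-catalysed dynamic kinetic resolution: the lactol enantiomers interconvert through the ring-opened aldehyde–acid while the enzyme irreversibly acetylates only the (R)-lactol (vinyl alcohol tautomerises to acetaldehyde), so the stereocentre is set by the enzyme active site and the carbonyl-chelated phenols are not acylated.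

Step 21
Reactants: 29 (R)-lactol acetate (as above)
Product: 30 target, (R)-lactol: (E)-4-oxo-4-{[C9 of the 4-formyl-3,8-dihydroxy-1-methyl depsidone]methoxy}but-2-enoic acid with ring D (R)-CH(OH) on C6
Conditions: same lipase, n-BuOH, t-BuOMe, 0–5 °C; filtration, evaporation below 20 °C
Reagents that add atoms: none
Why: Lipase-catalysed transesterification with butanol: the enzyme cleaves the acyl–oxygen bond of its preferred (R)-acetate, no bond to the stereocentre is broken so (R) is retained, and the cold, neutral, water-free medium is chosen to suppress ring–chain epimerisation and attack on the other esters.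

**Compound list**

1 | methyl 4-hydroxy-2-methoxybenzoate | COC(=O)c1ccc(O)cc1OC | starting material
2 | methyl 5-bromo-4-hydroxy-2-methoxybenzoate | COC(=O)c1cc(Br)c(O)cc1OC | intermediate
3 | methyl 5-bromo-3-formyl-4-hydroxy-2-methoxybenzoate | COC(=O)c1cc(Br)c(O)c(C=O)c1OC | intermediate
4 | methyl 5-bromo-4-hydroxy-3-(hydroxymethyl)-2-methoxybenzoate | COC(=O)c1cc(Br)c(O)c(CO)c1OC | intermediate
5 | methyl 8-bromo-5-methoxy-2,2-dimethyl-4H-1,3-benzodioxine-6-carboxylate | COC(=O)c1cc(Br)c2OC(C)(C)OCc2c1OC | intermediate
6 | methyl 5-methoxy-2,2-dimethyl-8-(4,4,5,5-tetramethyl-1,3,2-dioxaborolan-2-yl)-4H-1,3-benzodioxine-6-carboxylate | COC(=O)c1cc(B3OC(C)(C)C(C)(C)O3)c2OC(C)(C)OCc2c1OC | intermediate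
7 | methyl 8-hydroxy-5-methoxy-2,2-dimethyl-4H-1,3-benzodioxine-6-carboxylate | COC(=O)c1cc(O)c2OC(C)(C)OCc2c1OC | intermediate
8 | 1-fluoro-3-methoxy-5-methylbenzene (3-fluoro-5-methylanisole) | COc1cc(C)cc(F)c1 | starting material
9 | 2-bromo-1-fluoro-5-methoxy-3-methylbenzene | COc1cc(C)c(Br)c(F)c1 | intermediate
10 | (3-bromo-2-fluoro-6-methoxy-4-methylphenyl)lithium | [Li]c1c(F)c(Br)c(C)cc1OC | intermediate
11 | 3-bromo-2-fluoro-6-methoxy-4-methylbenzaldehyde | COc1cc(C)c(Br)c(F)c1C=O | intermediate
12 | 2-fluoro-3-formyl-4-methoxy-6-methylbenzoic acid | COc1cc(C)c(C(=O)O)c(F)c1C=O | intermediate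
13 | 3-formyl-4-methoxy-2-{[5-methoxy-6-(methoxycarbonyl)-2,2-dimethyl-4H-1,3-benzodioxin-8-yl]oxy}-6-methylbenzoic acid | Cc1cc(OC)c(C=O)c(Oc2cc(C(=O)OC)c(OC)c3COC(C)(C)Oc23)c1C(=O)O | intermediate
14 | 3-formyl-2-[2-hydroxy-3-(hydroxymethyl)-4-methoxy-5-(methoxycarbonyl)phenoxy]-4-methoxy-6-methylbenzoic acid | Cc1cc(OC)c(C=O)c(Oc2cc(C(=O)OC)c(OC)c(CO)c2O)c1C(=O)O | intermediate
15 | tert-butyldiphenylsilyl ester of 16 (bis-silyl derivative) | Cc1cc(OC)c(C=O)c(Oc2cc(C(=O)OC)c(OC)c(CO[Si](c3ccccc3)(c3ccccc3)C(C)(C)C)c2O)c1C(=O)O[Si](c1ccccc1)(c1ccccc1)C(C)(C)C | intermediate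
16 | 2-[3-({[tert-butyl(diphenyl)silyl]oxy}methyl)-2-hydroxy-4-methoxy-5-(methoxycarbonyl)phenoxy]-3-formyl-4-methoxy-6-methylbenzoic acid | Cc1cc(OC)c(C=O)c(Oc2cc(C(=O)OC)c(OC)c(CO[Si](c3ccccc3)(c3ccccc3)C(C)(C)C)c2O)c1C(=O)O | intermediate
17 | methyl 9-({[tert-butyl(diphenyl)silyl]oxy}methyl)-4-formyl-3,8-dimethoxy-1-methyl-11-oxo-11H-dibenzo[b,e][1,4]dioxepine-7-carboxylate | Cc1cc(OC)c(C=O)c2c1C(=O)Oc1c(CO[Si](c3ccccc3)(c3ccccc3)C(C)(C)C)c(OC)c(C(=O)OC)cc1O2 | intermediate
18 | 9-({[tert-butyl(diphenyl)silyl]oxy}methyl)-4-formyl-3,8-dimethoxy-1-methyl-11-oxo-11H-dibenzo[b,e][1,4]dioxepine-7-carboxylic acid | Cc1cc(OC)c(C=O)c2c1C(=O)Oc1c(CO[Si](c3ccccc3)(c3ccccc3)C(C)(C)C)c(OC)c(C(=O)O)cc1O2 | intermediate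
19 | dibromomethane | BrCBr | starting material
20 | 6-(bromomethyl) derivative of acid 18 | Cc1cc(OC)c(C=O)c2c1C(=O)Oc1c(CO[Si](c3ccccc3)(c3ccccc3)C(C)(C)C)c(OC)c(C(=O)O)c(CBr)c1O2 | intermediate
21 | ring D phthalide of 18 (lactone C7–C(=O)–O–CH2–C6), C9 CH2OTBDPS | Cc1cc(OC)c(C=O)c2c1C(=O)Oc1c(CO[Si](c3ccccc3)(c3ccccc3)C(C)(C)C)c(OC)c3C(=O)OCc3c1O2 | intermediate
22 | ring D phthalide with free C9 hydroxymethyl | Cc1cc(OC)c(C=O)c2c1C(=O)Oc1c(CO)c(OC)c3C(=O)OCc3c1O2 | intermediate
23 | (E)-4-tert-butoxy-4-oxobut-2-enoic acid (mono-tert-butyl fumarate) | OC(=O)/C=C/C(=O)OC(C)(C)C | starting material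
24 | tert-butyl fumarate ester of 22 at the C9 CH2O group | Cc1cc(OC)c(C=O)c2c1C(=O)Oc1c(COC(=O)/C=C/C(=O)OC(C)(C)C)c(OC)c3C(=O)OCc3c1O2 | intermediate
25 | geminal diacetate of 24 (C4 CH(OAc)2) | Cc1cc(OC)c(C(OC(C)=O)OC(C)=O)c2c1C(=O)Oc1c(COC(=O)/C=C/C(=O)OC(C)(C)C)c(OC)c3C(=O)OCc3c1O2 | intermediate
26 | racemic ring D bromide of 25 (C6–CHBr–O) | Cc1cc(OC)c(C(OC(C)=O)OC(C)=O)c2c1C(=O)Oc1c(COC(=O)/C=C/C(=O)OC(C)(C)C)c(OC)c3C(=O)OC(Br)c3c1O2 | intermediate
27 | racemic ring D lactol, 3,8-di-O-methyl, tert-butyl fumarate | Cc1cc(OC)c(C=O)c2c1C(=O)Oc1c(COC(=O)/C=C/C(=O)OC(C)(C)C)c(OC)c3C(=O)OC(O)c3c1O2 | intermediate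
28 | racemic target (lactol carbon unresolved) | Cc1cc(O)c(C=O)c2c1C(=O)Oc1c(COC(=O)/C=C/C(=O)O)c(O)c3C(=O)OC(O)c3c1O2 | intermediate
29 | (R)-lactol acetate of the target | Cc1cc(O)c(C=O)c2c1C(=O)Oc1c(COC(=O)/C=C/C(=O)O)c(O)c3c(c1O2)[C@H](OC(C)=O)OC3=O | intermediate
30 | CNP0379578.1, (R)-lactol | Cc1cc(O)c(C=O)c2c1C(=O)Oc1c(COC(=O)/C=C/C(=O)O)c(O)c3c(c1O2)[C@H](O)OC3=O | target

**Step count**

Total: 21 steps. Longest linear sequence: 18 steps (steps 1–5 and 9–21, from 1); the ring A branch (steps 6–8) has 3 steps.

**Steps most likely to fail**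

Step 14. Palladation of the flanked C6–H may be slower than O-alkylation of the carboxylate by dibromomethane or than thermal loss of the silyl group, so that ring D does not close. The fallback brings the ring D carbon in before the fragments are joined; it sets out from 7 and returns at 21. Phenol 7 is formylated at its only free ortho position (MgCl2, Et3N, paraformaldehyde, MeCN, reflux) to methyl 7-formyl-8-hydroxy-5-methoxy-2,2-dimethyl-4H-1,3-benzodioxine-6-carboxylate F1. NaBH4 in MeOH at 0 °C reduces it to the hydroxymethyl ester F2, whose alkoxide closes onto the neighbouring methyl ester to the phthalide phenol F3. Fluoride displacement on acid 12 (K2CO3, DMSO, 90 °C) gives the diaryl ether F4, and aqueous acetic acid removes the acetonide to the diol F5. Silylation as in step 11 passes through the bis-silyl derivative F6 to the silyl ether acid F7, and DCC lactonisation as in step 12 closes ring C and arrives at 21.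

Step 18. Hydrogen abstraction may not be selective for the ring D methylene; attack at the C9 methylene, the ring A methyl or the masked formyl carbon would give mixtures. The fallback oxidises ring D while C9 carries a chloromethyl group, which resists hydrogen abstraction far better, and brings in the fumarate afterwards by carboxylate alkylation instead of acylation; it sets out from 22 and returns at 27. Alcohol 22 is converted (MsCl, LiCl, 2,6-lutidine, DMF, 0 °C) into the benzylic chloride F8. Ac2O with catalytic I2 gives the chloride diacetate F9, and NBS with AIBN in PhCF3 gives the ring D bromide F10. Cesium tert-butyl fumarate F11 (from 23 and Cs2CO3, 2.2 equiv, DMF, rt) displaces both halides to the bis-fumarate F12. Mild aqueous acid (THF–H2O, cat. HCl, 45 °C) cleaves the acylal-type fumarate at the lactol carbon together with the geminal diacetate and returns to 27.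

Step 21. The freed lactol may epimerise during or after enzymatic deacetylation (the same ring opening that step 20 relies on), eroding the enantiomeric purity, or the enzyme may also touch the fumarate ester. The fallback is a crystallisation-induced asymmetric transformation; it sets out from 28 and returns at 30. Racemic 28 is stirred with one equivalent of N,N-dimethyl-1-phenylethylamine (one enantiomer, whichever a screen shows to crystallise the (R)-lactol) in a solvent from which the (R)-lactol ammonium salt F13 crystallises while the dissolved lactol keeps epimerising. Filtration and cold partition between ethyl acetate and dilute citric acid then release 30.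

**Further compounds**

F1 | step 14 | methyl 7-formyl-8-hydroxy-5-methoxy-2,2-dimethyl-4H-1,3-benzodioxine-6-carboxylate | COC(=O)c1c(C=O)c(O)c2OC(C)(C)OCc2c1OC
F2 | step 14 | methyl 8-hydroxy-7-(hydroxymethyl)-5-methoxy-2,2-dimethyl-4H-1,3-benzodioxine-6-carboxylate | COC(=O)c1c(CO)c(O)c2OC(C)(C)OCc2c1OC
F3 | step 14 | acetonide-protected phthalide phenol (lactone carbonyl next to OMe, CH2 next to OH) | COc1c2C(=O)OCc2c(O)c2OC(C)(C)OCc12
F4 | step 14 | diaryl ether from F3 and 12 | Cc1cc(OC)c(C=O)c(Oc2c3COC(=O)c3c(OC)c3COC(C)(C)Oc23)c1C(=O)O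
F5 | step 14 | diol acid from F4 (free phenol and hydroxymethyl) | Cc1cc(OC)c(C=O)c(Oc2c3COC(=O)c3c(OC)c(CO)c2O)c1C(=O)O
F6 | step 14 | bis-silyl derivative of F5 (silyl ether and silyl ester) | Cc1cc(OC)c(C=O)c(Oc2c3COC(=O)c3c(OC)c(CO[Si](c3ccccc3)(c3ccccc3)C(C)(C)C)c2O)c1C(=O)O[Si](c1ccccc1)(c1ccccc1)C(C)(C)C
F7 | step 14 | silyl ether acid (phthalide analogue of 16) | Cc1cc(OC)c(C=O)c(Oc2c3COC(=O)c3c(OC)c(CO[Si](c3ccccc3)(c3ccccc3)C(C)(C)C)c2O)c1C(=O)O
F8 | step 18 | 9-(chloromethyl) phthalide from 22 | Cc1cc(OC)c(C=O)c2c1C(=O)Oc1c(CCl)c(OC)c3C(=O)OCc3c1O2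
F9 | step 18 | geminal diacetate of F8 | Cc1cc(OC)c(C(OC(C)=O)OC(C)=O)c2c1C(=O)Oc1c(CCl)c(OC)c3C(=O)OCc3c1O2
F10 | step 18 | racemic ring D bromide of F9 | Cc1cc(OC)c(C(OC(C)=O)OC(C)=O)c2c1C(=O)Oc1c(CCl)c(OC)c3C(=O)OC(Br)c3c1O2
F11 | step 18 | cesium (E)-4-tert-butoxy-4-oxobut-2-enoate | [Cs+].[O-]C(=O)/C=C/C(=O)OC(C)(C)C
F12 | step 18 | racemic bis(tert-butyl fumarate): C9 CH2O ester and ring D lactol ester, C4 CH(OAc)2 | Cc1cc(OC)c(C(OC(C)=O)OC(C)=O)c2c1C(=O)Oc1c(COC(=O)/C=C/C(=O)OC(C)(C)C)c(OC)c3C(=O)OC(OC(=O)/C=C/C(=O)OC(C)(C)C)c3c1O2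
F13 | step 21 | N,N-dimethyl-1-phenylethylammonium salt of the (R)-lactol 30 (hand of the amine not drawn) | CC([NH+](C)C)c1ccccc1.Cc1cc(O)c(C=O)c2c1C(=O)Oc1c(COC(=O)/C=C/C(=O)[O-])c(O)c3c(c1O2)[C@H](O)OC3=O
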